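**Retrosynthetic overview**

1. Target 14 ⇐ its 5′-O-silyl ether 13 ⇐ aryl propiolate 12: the pyranone ring is cut at C4–C4a and closed last, by gold-catalysed hydroarylation of the alkyne.
2. Feature the plan rests on: O1, the C8 methoxy oxygen and O7 sit on the adjacent ring carbons C8a, C8 and C7, so they are the three oxygens of mirror-symmetric 2-methoxyresorcinol (two equivalent hydroxyls). C4a is its only free carbon ortho to O1 and lies para to O7.
3. 12 ⇐ 2-methoxyresorcinol 9 + propiolic acid 11 + epoxy alcohol 8 (Mitsunobu at C1′, then esterification).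
4. 8 ⇐ allylic alcohol 7 (Sharpless epoxidation; the oxirane is the first ring formed) ⇐ alkyne 4 (methylalumination, then formaldehyde) ⇐ prenal 1 + allenylboronate 2 (asymmetric propargylation sets C5′).
5. The C5′ oxygen is carried from step 1 as a silyl ether and is a spectator in the ring closure. Introducing it after ring closure would need a site-selective allylic C–H oxidation and would pass through a ketone β to the epoxide, which opens by elimination.

Key step: step 7

Remark: the sense of induction in step 1 is assigned by analogy with aryl and alkenyl aldehydes in the same reaction class. If analysis of 3 showed the 4S alcohol, the (S)-configured acid would be used and nothing else changes.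

**Step 1**
Reactants: 1 3-methylbut-2-enal; 2 allenylboronic acid pinacol ester
Product: 3 (4R)-6-methylhept-5-en-1-yn-4-ol
Conditions: (R)-3,3′-bis(2,4,6-triisopropylphenyl)-1,1′-binaphthyl-2,2′-diyl hydrogen phosphate (5 mol %), 4 Å molecular sieves, toluene, −20 → 0 °C; aq. NaHCO3
Reagents that add atoms: none
Why: Chiral phosphoric acid-catalysed propargylboration runs through a closed six-membered SE2′ transition state in which the acid bridges the boronate oxygen and the formyl hydrogen, so the allenyl unit is transferred through its γ-carbon and only the homopropargylic alcohol should form; the (R)-acid is expected to direct attack to the Re face of the enal, which sets C4 (the later C5′) as R, to be confirmed by Mosher ester analysis.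

**Step 2**
Reactants: 3 (4R)-6-methylhept-5-en-1-yn-4-ol
Product: 4 tert-butyl(dimethyl){[(4R)-6-methylhept-5-en-1-yn-4-yl]oxy}silane
Conditions: TBSCl, imidazole, DMF, rt
Reagents that add atoms: tert-butyldimethylsilyl chloride, CC(C)(C)[Si](C)(C)Cl
Why: Standard silylation of a secondary alcohol, which keeps this hydroxyl from quenching the organoaluminium reagent in step 3 and from directing epoxidation of the 6,7-alkene in step 4; the stereocentre is not touched.

**Step 3**
Reactants: 4 tert-butyl(dimethyl){[(4R)-6-methylhept-5-en-1-yn-4-yl]oxy}silane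
Product: 7 (2E,5R)-5-{[tert-butyl(dimethyl)silyl]oxy}-3,7-dimethylocta-2,6-dien-1-ol, via alkenyldimethylalane 5 (not isolated), via lithium alkenylbutyldimethylalanate 6 (not isolated)
Conditions: Me3Al, Cp2ZrCl2 (25 mol %), CH2Cl2, 0 °C → rt; evaporate; n-BuLi, THF–hexane, −78 → 0 °C; (CH2O)n, rt; aq. potassium sodium tartrate
Reagents that add atoms: trimethylaluminium, C[Al](C)C; paraformaldehyde (reacts as formaldehyde), C=O
Why: Negishi zirconium-catalysed methylalumination adds methyl and aluminium syn across the terminal alkyne with aluminium on the terminal carbon, and the derived alanate attacks formaldehyde with retention at the alkenyl carbon, so the hydroxymethyl group should end trans to the C4 chain (2E) while the silyl ether and the trisubstituted alkene stay untouched.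

**Step 4**
Reactants: 7 (2E,5R)-5-{[tert-butyl(dimethyl)silyl]oxy}-3,7-dimethylocta-2,6-dien-1-ol
Product: 8 [(2R,3R)-3-[(2R)-2-{[tert-butyl(dimethyl)silyl]oxy}-4-methylpent-3-en-1-yl]-3-methyloxiran-2-yl]methanol
Conditions: Ti(OiPr)4 (10 mol %), D-(−)-diethyl tartrate (12 mol %), t-BuOOH, 4 Å molecular sieves, CH2Cl2, −20 °C
Reagents that add atoms: tert-butyl hydroperoxide, CC(C)(C)OO
Why: Sharpless asymmetric epoxidation acts only on the alkene bearing the free allylic hydroxyl (the 6,7-alkene is an allylic silyl ether), and with D-(−)-diethyl tartrate an E-3-methylalk-2-en-1-ol of the geraniol type should give the (2R,3R)-epoxy alcohol under reagent control, the remote C5 centre having little influence.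

**Step 5**
Reactants: 8 [(2R,3R)-3-[(2R)-2-{[tert-butyl(dimethyl)silyl]oxy}-4-methylpent-3-en-1-yl]-3-methyloxiran-2-yl]methanol; 9 2-methoxyresorcinol (3 equiv)
Product: 10 2-methoxy-3-{[(2R,3R)-3-[(2R)-2-{[tert-butyl(dimethyl)silyl]oxy}-4-methylpent-3-en-1-yl]-3-methyloxiran-2-yl]methoxy}phenol
Conditions: PPh3, DIAD, THF, 0 °C → rt; excess 9 recovered
Reagents that add atoms: none
Why: In this Mitsunobu etherification the phenoxide displaces the oxyphosphonium group at the primary C1′, which is not a stereocentre, and leaves the adjacent epoxide intact; the two hydroxyls of 9 are equivalent, so only one mono-ether can form and the excess of 9 keeps double alkylation low.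

**Step 6**
Reactants: 10 2-methoxy-3-{[(2R,3R)-3-[(2R)-2-{[tert-butyl(dimethyl)silyl]oxy}-4-methylpent-3-en-1-yl]-3-methyloxiran-2-yl]methoxy}phenol; 11 propiolic acid
Product: 12 2-methoxy-3-{[(2R,3R)-3-[(2R)-2-{[tert-butyl(dimethyl)silyl]oxy}-4-methylpent-3-en-1-yl]-3-methyloxiran-2-yl]methoxy}phenyl prop-2-ynoate
Conditions: DCC, DMAP (5 mol %), CH2Cl2, −20 → 0 °C
Reagents that add atoms: none
Why: Steglich esterification (carbodiimide activation, acyl transfer by DMAP) acylates the remaining phenol; low temperature and little DMAP limit amine addition to the propiolate, and the epoxide, silyl ether and alkene are inert.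

**Step 7**
Reactants: 12 2-methoxy-3-{[(2R,3R)-3-[(2R)-2-{[tert-butyl(dimethyl)silyl]oxy}-4-methylpent-3-en-1-yl]-3-methyloxiran-2-yl]methoxy}phenyl prop-2-ynoate
Product: 13 7-{[(2R,3R)-3-[(2R)-2-{[tert-butyl(dimethyl)silyl]oxy}-4-methylpent-3-en-1-yl]-3-methyloxiran-2-yl]methoxy}-8-methoxy-2H-chromen-2-one
Conditions: Ph3PAuNTf2 (5 mol %), 4 Å molecular sieves, CH2Cl2, rt
Reagents that add atoms: none
Why: The cationic gold complex binds the alkyne of 12, and arene carbon C6 (ortho to the ester oxygen, para to the ether oxygen) attacks the terminal alkyne carbon in a Friedel–Crafts sense to form C4–C4a; loss of the arenium proton and protodeauration of the alkenylgold then give C3–H and release the catalyst, so the step is an isomerisation. The closest known reaction type is the gold-catalysed intramolecular hydroarylation of aryl alkynoates to coumarins. The pyranone ring closes in the 6-endo-dig mode. No stereocentre is formed, and the three existing ones are remote from the reacting atoms. The step needs site selectivity on the arene, which is fixed because C6 is the only free carbon ortho to the ester oxygen and is activated by the para ether oxygen, a pattern that also favours direct 6-endo attack over ipso attack. It also needs chemoselectivity for the alkyne over the epoxide, the trisubstituted alkene and the allylic silyl ether, which rests on the weak oxophilicity of the phosphine–gold cation at room temperature under dry conditions.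

**Step 8**
Reactants: 13 7-{[(2R,3R)-3-[(2R)-2-{[tert-butyl(dimethyl)silyl]oxy}-4-methylpent-3-en-1-yl]-3-methyloxiran-2-yl]methoxy}-8-methoxy-2H-chromen-2-one
Product: 14 7-{[(2R,3R)-3-[(2R)-2-hydroxy-4-methylpent-3-en-1-yl]-3-methyloxiran-2-yl]methoxy}-8-methoxy-2H-chromen-2-one
Conditions: Bu4NF (TBAF), AcOH (1:1), THF, 0 °C → rt
Reagents that add atoms: none
Why: Fluoride-mediated cleavage of the silicon–oxygen bond is driven by the strong Si–F bond; buffering with acetic acid keeps the medium near neutral so that the lactone and the epoxide should not meet alkoxide or hydroxide, and no stereocentre is touched.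

**Compound list**

1 | 3-methylbut-2-enal | CC(C)=CC=O | starting material
2 | allenylboronic acid pinacol ester (4,4,5,5-tetramethyl-2-(propa-1,2-dien-1-yl)-1,3,2-dioxaborolane) | C=C=CB1OC(C)(C)C(C)(C)O1 | starting material
3 | (4R)-6-methylhept-5-en-1-yn-4-ol | C#CC[C@@H](O)C=C(C)C | intermediate
4 | tert-butyl(dimethyl){[(4R)-6-methylhept-5-en-1-yn-4-yl]oxy}silane | C#CC[C@@H](O[Si](C)(C)C(C)(C)C)C=C(C)C | intermediate
5 | [(1E,4R)-4-{[tert-butyl(dimethyl)silyl]oxy}-2,6-dimethylhepta-1,5-dien-1-yl]dimethylalane | C[Al](C)/C=C(\C)C[C@@H](O[Si](C)(C)C(C)(C)C)C=C(C)C | intermediate (not isolated)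
6 | lithium butyl[(1E,4R)-4-{[tert-butyl(dimethyl)silyl]oxy}-2,6-dimethylhepta-1,5-dien-1-yl]dimethylalanate | [Li+].CCCC[Al-](C)(C)/C=C(\C)C[C@@H](O[Si](C)(C)C(C)(C)C)C=C(C)C | intermediate (not isolated)
7 | (2E,5R)-5-{[tert-butyl(dimethyl)silyl]oxy}-3,7-dimethylocta-2,6-dien-1-ol | OC/C=C(\C)C[C@@H](O[Si](C)(C)C(C)(C)C)C=C(C)C | intermediate
8 | [(2R,3R)-3-[(2R)-2-{[tert-butyl(dimethyl)silyl]oxy}-4-methylpent-3-en-1-yl]-3-methyloxiran-2-yl]methanol | OC[C@H]1O[C@]1(C)C[C@@H](O[Si](C)(C)C(C)(C)C)C=C(C)C | intermediate
9 | 2-methoxyresorcinol (2-methoxybenzene-1,3-diol) | COc1c(O)cccc1O | starting material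
10 | 2-methoxy-3-{[(2R,3R)-3-[(2R)-2-{[tert-butyl(dimethyl)silyl]oxy}-4-methylpent-3-en-1-yl]-3-methyloxiran-2-yl]methoxy}phenol | COc1c(O)cccc1OC[C@H]1O[C@]1(C)C[C@@H](O[Si](C)(C)C(C)(C)C)C=C(C)C | intermediate
11 | propiolic acid | C#CC(=O)O | starting material
12 | 2-methoxy-3-{[(2R,3R)-3-[(2R)-2-{[tert-butyl(dimethyl)silyl]oxy}-4-methylpent-3-en-1-yl]-3-methyloxiran-2-yl]methoxy}phenyl prop-2-ynoate | C#CC(=O)Oc1cccc(OC[C@H]2O[C@]2(C)C[C@@H](O[Si](C)(C)C(C)(C)C)C=C(C)C)c1OC | intermediate
13 | 7-{[(2R,3R)-3-[(2R)-2-{[tert-butyl(dimethyl)silyl]oxy}-4-methylpent-3-en-1-yl]-3-methyloxiran-2-yl]methoxy}-8-methoxy-2H-chromen-2-one | COc1c(OC[C@H]2O[C@]2(C)C[C@@H](O[Si](C)(C)C(C)(C)C)C=C(C)C)ccc2ccc(=O)oc12 | intermediate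
14 | 7-{[(2R,3R)-3-[(2R)-2-hydroxy-4-methylpent-3-en-1-yl]-3-methyloxiran-2-yl]methoxy}-8-methoxy-2H-chromen-2-one | COc1c(OC[C@H]2O[C@]2(C)C[C@@H](O)C=C(C)C)ccc2ccc(=O)oc12 | target

**Totals**

Total step count: 8. Longest linear sequence: 8 steps (1 → 14).

**Steps most likely to fail**

Step 7. The gold cation, or triflimide acid formed from it by traces of water, may open or rearrange the trisubstituted epoxide, ionise the allylic silyl ether or hydrate the alkyne faster than the arene attacks. The fallback closes the pyranone ring on the bare phenol before the side chain is attached. It sets out from 2-methoxyresorcinol 9, which under von Pechmann conditions (malic acid, conc. H2SO4, about 100 °C) should give 7-hydroxy-8-methoxy-2H-chromen-2-one F1, the two ring positions ortho to a hydroxyl being equivalent. Mitsunobu etherification of F1 with epoxy alcohol 8 (PPh3, DIAD, THF) then comes back to the route at coumarin 13.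

Step 1. Addition to the β,β-disubstituted enal may be slow, and the facial selectivity may be too low to carry forward. The fallback uses resolution in place of asymmetric catalysis. It sets out from aldehyde 1: zinc-mediated Barbier propargylation (propargyl bromide, Zn, THF–aq. NH4Cl) should give racemic 6-methylhept-5-en-1-yn-4-ol F2. Sharpless kinetic resolution of this secondary allylic alcohol (Ti(OiPr)4, L-(+)-diisopropyl tartrate, t-BuOOH 0.6 equiv, CH2Cl2, −20 °C) should epoxidise the 4S enantiomer to (1S)-1-[(2S)-3,3-dimethyloxiran-2-yl]but-3-yn-1-ol F3 and leave the 4R alcohol, which is the point of return, compound 3. Because the alkene carries a cis methyl group the rate ratio is expected to be moderate, so the resolution would be run past half conversion.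

Step 5. The diol may be etherified twice, or the phenol or the reduced azo reagent may attack the epoxide, and the mono-ether may be hard to separate from the hydrazide. The fallback uses alkylation in place of redox condensation. It sets out from epoxy alcohol 8, which with 3-nitrobenzenesulfonyl chloride, Et3N and DMAP in CH2Cl2 should give [(2R,3R)-3-[(2R)-2-{[tert-butyl(dimethyl)silyl]oxy}-4-methylpent-3-en-1-yl]-3-methyloxiran-2-yl]methyl 3-nitrobenzenesulfonate F4. Displacement at the primary carbon by the mono-phenoxide of 9 (excess 9, Cs2CO3, DMF, rt) comes back to the route at phenol 10.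

**Further compounds**

F1 | step 7 | 7-hydroxy-8-methoxy-2H-chromen-2-one | COc1c(O)ccc2ccc(=O)oc12
F2 | step 1 | rac-6-methylhept-5-en-1-yn-4-ol | C#CCC(O)C=C(C)C
F3 | step 1 | (1S)-1-[(2S)-3,3-dimethyloxiran-2-yl]but-3-yn-1-ol | C#CC[C@H](O)[C@@H]1OC1(C)C
F4 | step 5 | [(2R,3R)-3-[(2R)-2-{[tert-butyl(dimethyl)silyl]oxy}-4-methylpent-3-en-1-yl]-3-methyloxiran-2-yl]methyl 3-nitrobenzenesulfonate | O=S(=O)(OC[C@H]1O[C@]1(C)C[C@@H](O[Si](C)(C)C(C)(C)C)C=C(C)C)c1cccc([N+](=O)[O-])c1
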